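All runs were computed on assumed constants; the scatter is artificial.

Late in the beta run, between 2.00 min and 4.00 min, the target gains 12 percentage points while the starting material loses 5 points. The ratio of these two, g = 2.42, a reading with its scatter, is taken as the target still to come per point of starting material remaining. It exceeds one, so the target draws on a store behind the starting material, and the likely store is the other conformer. A molecule flips between the two forms and has a chance of becoming target along the way. If g holds, the beta run ends near 40.6 %.

the same everywhere: starting material 0.80 M; precatalyst 0.057 mol%
- alpha: added ligand 0.32 mM; temperature 34 °C; run made earlier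
- beta: added ligand 0.48 mM; temperature 75 °C; run made earlier
- Sunday's: added ligand 0.64 mM; temperature 90 °C; time 2.5 min
- Thursday's: added ligand 0.64 mM; temperature 65 °C; time 2.5 min
- Saturday's: added ligand 0.64 mM; temperature 40 °C; time 2.5 min
- Friday's: added ligand 0.64 mM; temperature 15 °C; time 2.5 min

- alpha (time / min: target / %, starting material / %): 2.50: 0.2, 95.5; 4.00: 1.0, 91.1; 5.00: 0.8, 88.6; 8.00: 2.1, 82.8; 12.0: 3.1, 75.0; 20.0: 7.9, 59.7; 30.0: 16.2, 43.9
- beta (time / min: target / %, starting material / %): 0.333: 1.3, 46.4; 0.500: 2.8, 34.4; 0.667: 4.3, 26.3; 1.00: 7.4, 18.9; 2.00: 15.7, 10.3; 3.00: 22.9, 7.3; 4.00: 27.8, 5.3

(readings scatter by 0.5 percentage points)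

- in a conversion other conformer counts as not yet reacted

1. the best flask by amount of target, in percent of the starting material charged; "all alike" if 1.5 percentage points covers them all (Sunday's / Thursday's / Saturday's / Friday's / all alike)
2. amount of target at the end, in percent of the starting material charged, Sunday's
3. amount of target at the end, in percent of the starting material charged, Thursday's
4. amount of target at the end, in percent of the starting material charged, Saturday's
5. amount of target at the end, in percent of the starting material charged, Friday's

The beta run shows a ladder of times. On the fastest rung, the starting material first falls with a half-life of 0.408 min, yet the target reads 4.3 % at 0.667 min: this is the flip, a pre-equilibrium in appearance. On the next rung, the late half-life of the starting material reads 2.09 min, and the store drains. The alpha run, at 34 °C, has a half-life of the starting material that reads 24.7 min between 5.00 min and 30.0 min, and its target reads 0.2 % at 2.50 min. The effect of the added ligand stays unread, since it changes together with the temperature.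

My own reckoning therefore puts Sunday's, the hottest flask at 90 °C, on the draining rung within 2.5 min, and so first. Saturday's and Friday's, near or below the alpha temperature, should hold about the alpha target reading at 2.50 min or less.

The forecast, holding that “Sunday's is probably best”, gives 21 %, 10.5 %, 0.3 % and 0 % for Sunday's, Thursday's, Saturday's and Friday's.

The flasks give 25.2 %, 7.25 %, 0.249 % and 0 % in that order, so Sunday's is best.

    catalyst + other conformer → catalyst + isomer of the product (k = 140 /M/s, Ea = 57.0 kJ/mol)
    catalyst + added ligand ⇌ idle complex, settled at all times (K = 17000 /M, ΔH = −8.00 kJ/mol)
    precatalyst ⇌ catalyst (K = 1.80, k = 0.0630 /s, Ea = 95.0 kJ/mol, ΔH = −28.0 kJ/mol)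
    starting material + catalyst → catalyst + target (k = 330 /M/s, Ea = 51.0 kJ/mol)
    starting material ⇌ other conformer (K = 5.10, k = 0.180 /s, Ea = 102 kJ/mol, ΔH = 14.0 kJ/mol)
    (constants at 90 °C)

Sunday's falls short of the charge mainly because of the loss of starting material to other conformer: without that step the same flask gives 95.1 % instead of 25.2 %. At the end, Sunday's holds 3.3 % of starting material, so g, carried over from the beta run with its other temperature and ligand, points to 33.2 % finally, and the flask gives 31.6 % at 25.0 min.

Sunday's read later, at 6.0 min, has 0.27 % of starting material left, so g gives 32.5 % of target there. The computed value is 31.1 %.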